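The earlier runs and the new flask are simulated with constants of no real substance; the scatter is artificial.

A small charge of stray impurity, 0.10 mM, stands against 0.25 mM of initiator in this flask, which also holds free monomer, transfer agent and protic impurity. The two earlier runs differ from it in the stray impurity.

| flask | free monomer | transfer agent | protic impurity | initiator | stray impurity | remark | time |
|---|---|---|---|---|---|---|---|
| grey | 0.050 M | 0.015 M | 0.015 M | 0.25 mM | 0.050 mM | run made earlier |  |
| red | 0.050 M | 0.015 M | 0.015 M | 0.25 mM | 0.20 mM | run made earlier |  |
| flask | 0.050 M | 0.0150 M | 0.0150 M | 0.25 mM | 0.10 mM |  | 6.0 d |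

| run | time / d | monomer in chains / % | free monomer / % |
|---|---|---|---|
| grey | 0.417 | 34.2 | 35.6 |
| grey | 0.833 | 47.3 | 22.2 |
| grey | 2.08 | 57.4 | 13.6 |
| grey | 5.00 | 58.6 | 12.5 |
| red | 1.25 | 24.1 | 45.5 |
| red | 2.50 | 30.3 | 43.4 |
| red | 4.00 | 28.5 | 42.0 |
| red | 5.00 | 28.3 | 40.3 |

(standard deviation of a reading: 1 percentage point)

- the average divides the monomer in chains by the number of chains begun, living and dead together
- candidate steps: free monomer + initiator -> living end + monomer in chains; free monomer + living end -> monomer in chains + living end; living end + transfer agent -> dead chain; initiator + monomer in chains -> spent initiator A; initiator + stray impurity -> spent initiator B; protic impurity + free monomer -> quenched substrate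
- the earlier runs do not show the number of chains; that part of a forecast is a guess

- average number of monomer units in a chain (chains begun, living or dead) at 6.0 d
- part of the free monomer that has reacted at 6.0 d

The readings give a ladder of times. On the first rung stands the protic impurity: at 0.417 d in the grey run, monomer in chains and free monomer add up to 69.8% of the charge, and the gap matches the protic impurity, 30.0% of the free monomer. On the next rung chains grow: grey free monomer falls to 13.6% by 2.08 d, then reads 12.5% at 5.00 d, a change near the scatter. So grey growth has levelled off within about the scatter, and a plateau is expected in this flask at 6.0 d.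

Its height can be reckoned as a correction to the initiator. If stray impurity destroys initiator one for one before chains begin, the starters S, initiator charge minus stray impurity charge, 0.150 mM in this flask, are 0.200 mM in grey and 0.0500 mM in red. Grey over red, S stands at 4.00, while ln(available monomer/free monomer), available meaning monomer in chains plus free monomer, stands at 3.27 at the last readings, a rough match. Scaling grey by S gives 1.30 for this flask, so free monomer near 19.3%, c near 80.7%, and, guessing one chain per starter, dp near 173.

The forecast gives 175 for dp and 81% for c, and warns: “The chain count is unobserved, so this is a guess.”

The flask gives 180 and 82.1%.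

    free monomer + initiator → living end + monomer in chains (k = 0.330 M⁻¹ min⁻¹)
    free monomer + living end → monomer in chains + living end, rate k2*[living end]*[free monomer] (k = 8.30 M⁻¹ min⁻¹)
    living end + transfer agent → dead chain (kL = 0.0590 M⁻¹ min⁻¹)
    initiator + monomer in chains → spent initiator A (k = 0.250 M⁻¹ min⁻¹)
    initiator + stray impurity → spent initiator B (k = 740 M⁻¹ min⁻¹)
    protic impurity + free monomer → quenched substrate (k = 6.40 M⁻¹ min⁻¹)

In this flask, with the stray impurity held at its charge, the initiator's half-life by that step, 0.16 h, is shorter than the 0.700 h it has against free monomer held as charged, and 0.00756% of the stray impurity's charge remains at 6.00 d. This flask holds 0.144 mM of chains against S of 0.150 mM, and monomer in chains over S gives 174 beside the 180 found. The neighbour with 0.025 M of transfer agent has the same S, and its monomer in chains over S gives 131 beside its simulated 135.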